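Ring B carries oxygen on four adjacent carbons; the outer two, the lactone oxygen of ring C and the pyranone oxygen of ring D, are para to each other, with the diaryl ether oxygen and the free phenol between them. That is a hydroquinone flanked by the two vinylic oxygens of a squaric ester. Ring B is built from a cyclobutenone carrying the ring A aryloxy group, a methoxy group and an (E)-propenyl carbinol: heating opens it to a dienylketene, which closes to the pentasubstituted hydroquinone through one C–C bond between the ketene carbon and the methyl-bearing alkene carbon. The crowded diaryl ether comes from acyl-type substitution on a squaric ester chloride.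

Key step: step 7

Assumption: the target has no stereocentre; the carbinol carbon of 12 is formed as a racemate and is erased in step 7, and the (E)-geometry of the propenyl group affects only the rate of that step.

Step 1
Reactants: 1 orsellinic acid (2,4-dihydroxy-6-methylbenzoic acid)
Product: 3 allyl 2-hydroxy-4-methoxy-6-methylbenzoate, via allyl orsellinate 2 (not isolated)
Conditions: allyl bromide (1.0 equiv), KHCO3, DMF, rt; then MeI (1.1 equiv), K2CO3, rt
Reagents that add atoms: allyl bromide C=CCBr; iodomethane CI
Why: Sequential SN2 O-alkylation should take the carboxylate first under bicarbonate and then the para phenol under carbonate, because the ortho hydroxyl is hydrogen-bonded to the ester and is the least nucleophilic site; the allyl ester is chosen because a di-ortho-substituted benzoate resists saponification later.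

Step 2
Reactants: 3 allyl 2-hydroxy-4-methoxy-6-methylbenzoate
Product: 4 allyl 3-formyl-2-hydroxy-4-methoxy-6-methylbenzoate
Conditions: MgCl2, Et3N, (CH2O)n, MeCN, reflux
Reagents that add atoms: paraformaldehyde (as formaldehyde) C=O
Why: Magnesium-phenoxide-directed ortho-formylation (Casnati–Skattebøl reaction) delivers formaldehyde only ortho to the free phenol, and C3 is the only such carbon that bears hydrogen.

Step 3
Reactants: 4 allyl 3-formyl-2-hydroxy-4-methoxy-6-methylbenzoate
Product: 5 allyl 3-(1,3-dioxolan-2-yl)-2-hydroxy-4-methoxy-6-methylbenzoate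
Conditions: ethylene glycol, TsOH·H2O (cat.), toluene, Dean–Stark, reflux; Et3N before concentration
Reagents that add atoms: ethylene glycol OCCO
Why: Acid-catalysed acetalisation with azeotropic removal of water should mask the aldehyde against the organolithium of step 6, the hindered allyl ester being inert to transesterification.

Step 4
Reactants: 6 squaric acid (3,4-dihydroxycyclobut-3-ene-1,2-dione)
Product: 7 squaryl dichloride (3,4-dichlorocyclobut-3-ene-1,2-dione)
Conditions: (COCl)2, DMF (cat.), CH2Cl2, reflux
Reagents that add atoms: oxalyl chloride ClC(=O)C(=O)Cl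
Why: Acid chloride formation through the chloroiminium species from DMF and oxalyl chloride converts the vinylogous diacid into the vinylogous diacid chloride.

Step 5
Reactants: 7 squaryl dichloride; 5 allyl 3-(1,3-dioxolan-2-yl)-2-hydroxy-4-methoxy-6-methylbenzoate
Product: 9 allyl 3-(1,3-dioxolan-2-yl)-4-methoxy-2-[(2-methoxy-3,4-dioxocyclobut-1-en-1-yl)oxy]-6-methylbenzoate (aryl methyl squarate), via 3-chloro-4-methoxycyclobut-3-ene-1,2-dione 8 (not isolated)
Conditions: MeOH (1.0 equiv), CH2Cl2, −40 → 0 °C, volatiles removed; then 5 premixed with Et3N, CH2Cl2, −78 → 0 °C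
Reagents that add atoms: methanol CO
Why: Two successive addition–elimination (vinylogous acyl substitution) steps, the first stopping at the ester chloride because the methoxy donor deactivates the remaining chloride, and the second irreversible because chloride leaves, whereas a dialkyl squarate would not give up alkoxide for the better leaving aryloxide.

Step 6
Reactants: 10 (E)-1-bromoprop-1-ene; 9 aryl methyl squarate
Product: 12 allyl 3-(1,3-dioxolan-2-yl)-2-{[3-hydroxy-2-methoxy-4-oxo-3-[(E)-prop-1-enyl]cyclobut-1-en-1-yl]oxy}-4-methoxy-6-methylbenzoate (racemic at the carbinol carbon), via (E)-prop-1-enyllithium 11 (not isolated)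
Conditions: 10, t-BuLi (2 equiv per 10), Et2O, −78 °C; added to 9, THF, −78 °C; aq NH4Cl, −78 °C
Reagents that add atoms: none
Why: Halogen–lithium exchange with retention followed by 1,2-addition of the alkenyllithium to the more electrophilic ketone, the one conjugated through the ring double bond with the weaker aryloxy donor and flanked by the small methoxy-bearing carbon, while the hindered ester and the acetal are inert at −78 °C.

Step 7
Reactants: 12 4-hydroxy-3-methoxy-4-[(E)-prop-1-enyl]-2-(ring A aryloxy)cyclobut-2-enone
Product: 13 allyl 2-(3,6-dihydroxy-2-methoxy-5-methylphenoxy)-3-(1,3-dioxolan-2-yl)-4-methoxy-6-methylbenzoate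
Conditions: degassed p-xylene, 138 °C, argon
Reagents that add atoms: none
Why: Thermal conrotatory four-electron opening of the cyclobutenone breaks the bond between the ketone carbon and the carbinol carbon and gives the dienylketene O=C=C(OAr)–C(OMe)=C(OH)–CH=CH–CH3, whose ketene carbon then bonds to the methyl-bearing alkene terminus, and the resulting cyclohexadienone enolises to the hydroquinone. This is the Moore rearrangement of 4-alkenyl-4-hydroxycyclobutenones derived from squaric esters. Ring B is closed in a six-electron disrotatory electrocyclic mode with one new C–C bond; no stereocentre results, since the sp3 carbon formed at the methyl-bearing terminus becomes aromatic on tautomerisation and the carbinol centre of 12 disappears. The step needs torquoselectivity: the hydroxyl, the strongest donor on the breaking carbon, should rotate outward, which turns the propenyl group inward toward the ketene, and the (E)-geometry keeps the methyl group on the outside of the closing terminus. Regiochemistry needs no control here, because the aryloxy carbon is already next to the ketene carbon in 12, so the hydroxyl beside the ether ends up next to the methyl group and the other hydroxyl next to the only ring CH. Exclusion of air should keep the electron-rich hydroquinone from going on to the quinone.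

Step 8
Reactants: 13 hydroquinone diaryl ether (allyl ester and dioxolane)
Product: 15 2-(3,6-dihydroxy-2-methoxy-5-methylphenoxy)-3-formyl-4-methoxy-6-methylbenzoic acid, via dioxolane acid 14 (not isolated)
Conditions: Pd(PPh3)4 (cat.), morpholine, THF, rt, argon; then 1 M HCl, THF–H2O, rt
Reagents that add atoms: water O
Why: Allyl transfer to morpholine through a π-allyl complex of zerovalent palladium (Tsuji–Trost deallylation) frees the hindered acid without attack at its carbonyl carbon, and the electron-rich aryl dioxolane is then hydrolysed by dilute acid once the amine is protonated.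

Step 9
Reactants: 15 2-(3,6-dihydroxy-2-methoxy-5-methylphenoxy)-3-formyl-4-methoxy-6-methylbenzoic acid
Product: 16 7-hydroxy-3,6-dimethoxy-1,9-dimethyl-11-oxo-11H-dibenzo[b,e][1,4]dioxepine-4-carbaldehyde (depsidone with rings A, B and C)
Conditions: DCC, THF–toluene (high dilution), rt
Reagents that add atoms: none
Why: Carbodiimide lactonisation, in which the O-acylisourea of the acid is captured by the only hydroxyl that can reach it, the one ortho to the ether oxygen, closing the seven-membered ring C, while dilution suppresses intermolecular acylation of the other phenol.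

Step 10
Reactants: 16 depsidone phenol; 17 3-methylbut-2-enoic acid
Product: 18 dimethyl ether of the target (16 with O7 and C8 bridged by C(CH3)2–CH2–C(=O), carbonyl on C8, forming the 2,2-dimethylchroman-4-one ring D)
Conditions: P2O5, MeSO3H, 70 °C
Reagents that add atoms: none
Why: Friedel–Crafts acylation at C8, the only unsubstituted carbon of ring B and ortho to the free phenol, followed by acid-catalysed oxa-Michael closure of that phenol onto the β,β-dimethyl enone, is the standard one-pot route to 2,2-dimethylchroman-4-ones, ring A being deactivated by its formyl and acyl groups.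

Step 11
Reactants: 18 dimethyl ether of the target
Product: 19 target depsidone (18 with both methoxy groups as free hydroxyls)
Conditions: BBr3, CH2Cl2, −78 → 0 °C; then H2O
Reagents that add atoms: none
Why: Lewis-acid ether cleavage (BBr3 demethylation) should remove both methyl groups, one assisted by chelation to the ortho formyl group and the other as the crowded central ether of three adjacent oxygens, whereas the aryl lactone has no alkyl–oxygen bond and the ring D oxygen is a weakly basic vinylogous ester oxygen.

Compound list
1 | orsellinic acid (2,4-dihydroxy-6-methylbenzoic acid) | Cc1cc(O)cc(O)c1C(=O)O | starting material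
2 | allyl orsellinate (prop-2-enyl 2,4-dihydroxy-6-methylbenzoate) | Cc1cc(O)cc(O)c1C(=O)OCC=C | intermediate
3 | allyl 2-hydroxy-4-methoxy-6-methylbenzoate | Cc1cc(OC)cc(O)c1C(=O)OCC=C | intermediate
4 | allyl 3-formyl-2-hydroxy-4-methoxy-6-methylbenzoate | Cc1cc(OC)c(C=O)c(O)c1C(=O)OCC=C | intermediate
5 | allyl 3-(1,3-dioxolan-2-yl)-2-hydroxy-4-methoxy-6-methylbenzoate | Cc1cc(OC)c(C2OCCO2)c(O)c1C(=O)OCC=C | intermediate
6 | squaric acid (3,4-dihydroxycyclobut-3-ene-1,2-dione) | O=C1C(=O)C(O)=C1O | starting material
7 | squaryl dichloride (3,4-dichlorocyclobut-3-ene-1,2-dione) | O=C1C(=O)C(Cl)=C1Cl | intermediate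
8 | 3-chloro-4-methoxycyclobut-3-ene-1,2-dione | COC1=C(Cl)C(=O)C1=O | intermediate
9 | allyl 3-(1,3-dioxolan-2-yl)-4-methoxy-2-[(2-methoxy-3,4-dioxocyclobut-1-en-1-yl)oxy]-6-methylbenzoate | COC1=C(Oc2c(C3OCCO3)c(OC)cc(C)c2C(=O)OCC=C)C(=O)C1=O | intermediate
10 | (E)-1-bromoprop-1-ene | C/C=C/Br | starting material
11 | (E)-prop-1-enyllithium | C/C=C/[Li] | intermediate
12 | allyl 3-(1,3-dioxolan-2-yl)-2-{[3-hydroxy-2-methoxy-4-oxo-3-[(E)-prop-1-enyl]cyclobut-1-en-1-yl]oxy}-4-methoxy-6-methylbenzoate, racemic | C/C=C/C1(O)C(OC)=C(Oc2c(C3OCCO3)c(OC)cc(C)c2C(=O)OCC=C)C1=O | intermediate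
13 | allyl 2-(3,6-dihydroxy-2-methoxy-5-methylphenoxy)-3-(1,3-dioxolan-2-yl)-4-methoxy-6-methylbenzoate | Cc1cc(O)c(OC)c(Oc2c(C3OCCO3)c(OC)cc(C)c2C(=O)OCC=C)c1O | intermediate
14 | 2-(3,6-dihydroxy-2-methoxy-5-methylphenoxy)-3-(1,3-dioxolan-2-yl)-4-methoxy-6-methylbenzoic acid | Cc1cc(O)c(OC)c(Oc2c(C3OCCO3)c(OC)cc(C)c2C(=O)O)c1O | intermediate
15 | 2-(3,6-dihydroxy-2-methoxy-5-methylphenoxy)-3-formyl-4-methoxy-6-methylbenzoic acid | Cc1cc(O)c(OC)c(Oc2c(C=O)c(OC)cc(C)c2C(=O)O)c1O | intermediate
16 | 7-hydroxy-3,6-dimethoxy-1,9-dimethyl-11-oxo-11H-dibenzo[b,e][1,4]dioxepine-4-carbaldehyde | Cc1cc(OC)c(C=O)c2c1C(=O)Oc1c(C)cc(O)c(OC)c1O2 | intermediate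
17 | 3-methylbut-2-enoic acid | CC(C)=CC(=O)O | starting material
18 | dimethyl ether of the target (ring D fused at O7–C8 of 16, both methoxy groups intact) | Cc1cc(OC)c(C=O)c2c1C(=O)Oc1c(C)c3c(c(OC)c1O2)OC(C)(C)CC3=O | intermediate
19 | target depsidone CNP0271978.0 | Cc1cc(O)c(C=O)c2c1C(=O)Oc1c(C)c3c(c(O)c1O2)OC(C)(C)CC3=O | target

Total step count: 11. Longest linear sequence: 10 steps (steps 1–3 and 5–11, from orsellinic acid).

Steps most likely to fail

Step 6. The alkenyllithium may attack the other ring ketone, or the aryloxy-bearing carbon with loss of aryloxide; the carbinol would then sit on the wrong side and methyl and hydrogen would be transposed on ring B. The fallback sets out from 7 and 5 and returns at 12. Compound 7 is treated with two equivalents of 5 and Et3N (CH2Cl2, −40 °C → rt) to give the symmetrical bis(aryl) squarate F1, in which both ketones are equivalent. Addition of 11 (THF, −78 °C; aq NH4Cl) gives the bis(aryloxy) carbinol F2. NaOMe (1 equiv, MeOH–THF, −40 → 0 °C) then exchanges only the aryloxy group on the carbon β to the ketone by addition–elimination, since the α-aryloxy group has no such path. This gives 12 with regiochemistry fixed by construction, and one equivalent of 5 is recovered.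

Step 7. Ring opening may occur with the hydroxyl turned inward, after which the hydroxyl adds to the ketene and a butenolide forms; the hydroquinone may also be oxidised by traces of air during heating and isolation. The fallback sets out from 9 and 11 and returns at 13. The lithium alkoxide formed from 9 and 11 is quenched at −78 °C with TMSCl in place of NH4Cl to give the trimethylsilyl ether F3. Thermolysis in degassed p-xylene should give the mono-silylated hydroquinone F4, in which the ketene cannot be intercepted by a free hydroxyl and one oxygen stays protected. K2CO3 (cat.) in MeOH at 0 °C under argon removes the silyl group and gives 13, which is taken on without storage.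

Step 10. In the strong acid the di-ortho-substituted lactone may ionise to an acylium ion and open, ring A may be acylated, or the formyl group may condense with ring B of a second molecule. The fallback sets out from 16 and 17 and returns at 18. The ring B phenol of 16 is esterified with 17 under neutral conditions (DCC, DMAP cat., CH2Cl2, rt) to give the aryl 3-methylbut-2-enoate F5. A Fries rearrangement (BF3·OEt2, 1,2-dichloroethane, 70 °C) then moves the acyl group to C8, the only free ortho position, and the liberated phenol closes ring D by oxa-Michael addition to give 18.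

Further compounds
F1 | step 6 | bis(aryl) squarate: 3,4-bis[2-(allyloxycarbonyl)-6-(1,3-dioxolan-2-yl)-5-methoxy-3-methylphenoxy]cyclobut-3-ene-1,2-dione | O=C1C(=O)C(Oc2c(C3OCCO3)c(OC)cc(C)c2C(=O)OCC=C)=C1Oc1c(C2OCCO2)c(OC)cc(C)c1C(=O)OCC=C
F2 | step 6 | bis(aryloxy) carbinol: 4-hydroxy-4-[(E)-prop-1-enyl]-2,3-bis(ring A aryloxy)cyclobut-2-enone, racemic | C/C=C/C1(O)C(Oc2c(C3OCCO3)c(OC)cc(C)c2C(=O)OCC=C)=C(Oc2c(C3OCCO3)c(OC)cc(C)c2C(=O)OCC=C)C1=O
F3 | step 7 | trimethylsilyl ether of 12 | C/C=C/C1(O[Si](C)(C)C)C(OC)=C(Oc2c(C3OCCO3)c(OC)cc(C)c2C(=O)OCC=C)C1=O
F4 | step 7 | mono-silylated hydroquinone: 13 with the hydroxyl next to the ring CH as its trimethylsilyl ether | Cc1cc(O[Si](C)(C)C)c(OC)c(Oc2c(C3OCCO3)c(OC)cc(C)c2C(=O)OCC=C)c1O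
F5 | step 10 | 3-methylbut-2-enoate ester of the 7-hydroxyl of 16 | Cc1cc(OC)c(C=O)c2c1C(=O)Oc1c(C)cc(OC(=O)C=C(C)C)c(OC)c1O2
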